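**Plan** (target numbering: O1, C2 bearing the 3-hydroxy-4,5-dimethoxyphenyl group, C3, C4, C5 bearing the 3,4,5-trimethoxyphenyl group)

1. Retrosynthesis: the C3 and C4 methyl groups are traced back to a cis-fused γ-lactone (C3–C(=O)–O–CH2–C4) plus a removable CO2Me on C3; the tetrahydrofuran is then cut at O1–C5 and C2–C3.
2. This gives an aryl aldehyde (C2 and O1) and a lactone-fused donor–acceptor cyclopropane (C3–C4–C5). The cut is possible because C5 is a benzylic ether carbon (aryl donor) and C3, raised to the malonate level, is an acceptor carbon 1,3-related to it through C4.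
3. Forward: aryl alkyne → Z-alkene → enantioselective malonate-carbene cyclopropanation → lactonisation → Lewis-acid (3+2) ring expansion of the three-membered ring to the five-membered ring by insertion of the aldehyde C=O → demethoxycarbonylation → lactone to two methyl groups → debenzylation.
4. Stereochemistry: C4 comes from the ligand-controlled cyclopropanation and is never touched again; C5 from SN2 inversion at the cis (endo-aryl) cyclopropane carbon (gives 4,5-trans); C2 from the 2,5-cis, convex-face ring closure; C3 from the cis ring fusion of the lactone tether (gives 3,4-cis and 2,3-trans).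

Key step: step 6

Remarks on the chemistry: the antipode of the bis(oxazoline) ligand in step 3 is assumed to be the one that gives the (2S,3S)-cyclopropane; the sense of induction on this Z-alkene has to be confirmed, and both ligand antipodes are accessible. Ylide 5 is taken as a catalogue reagent.

**Step 1**
Reactants: 1 5-iodo-1,2,3-trimethoxybenzene; 2 tert-butyldimethyl(prop-2-yn-1-yloxy)silane
Product: 3 tert-butyldimethyl{[3-(3,4,5-trimethoxyphenyl)prop-2-yn-1-yl]oxy}silane
Conditions: Pd(PPh3)2Cl2 (2 mol%), CuI (4 mol%), Et3N, THF, rt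
Reagents that add atoms: none
Why: Sonogashira coupling of an electron-rich aryl iodide with a terminal alkyne is routine, and the silyl ether is inert to Pd/Cu/amine.

**Step 2**
Reactants: 3 tert-butyldimethyl{[3-(3,4,5-trimethoxyphenyl)prop-2-yn-1-yl]oxy}silane
Product: 4 (Z)-tert-butyldimethyl{[3-(3,4,5-trimethoxyphenyl)prop-2-en-1-yl]oxy}silane
Conditions: H2 (1 atm), Lindlar catalyst, quinoline, EtOAc, rt
Reagents that add atoms: none
Why: Lindlar semihydrogenation delivers both hydrogens syn on the poisoned Pd surface, so the Z geometry needed for a cis cyclopropane should be set, with quinoline suppressing over-reduction.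

**Step 3**
Reactants: 4 (Z)-tert-butyldimethyl{[3-(3,4,5-trimethoxyphenyl)prop-2-en-1-yl]oxy}silane; 5 dimethyl 2-(phenyl-λ3-iodanylidene)malonate
Product: 6 dimethyl (2S,3S)-3-{[(tert-butyldimethylsilyl)oxy]methyl}-2-(3,4,5-trimethoxyphenyl)cyclopropane-1,1-dicarboxylate (aryl and CH2OTBS cis)
Conditions: 5 (1.5 equiv), [Cu(MeCN)4]PF6 (5 mol%), chiral side-arm bis(oxazoline) ligand (6 mol%), 4 Å MS, PhMe, 0 °C → rt
Reagents that add atoms: none
Why: Cu(I)–bis(oxazoline)-catalysed asymmetric cyclopropanation of a cis-1,2-disubstituted aryl alkene with a malonate iodonium ylide is a concerted carbene transfer, so the Z geometry should become the cis relationship of aryl and CH2OTBS while the ligand selects the alkene face and thereby sets both stereocentres.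

**Step 4**
Reactants: 6 dimethyl (2S,3S)-3-{[(tert-butyldimethylsilyl)oxy]methyl}-2-(3,4,5-trimethoxyphenyl)cyclopropane-1,1-dicarboxylate
Product: 8 methyl (1R,5S,6S)-2-oxo-6-(3,4,5-trimethoxyphenyl)-3-oxabicyclo[3.1.0]hexane-1-carboxylate (aryl endo), via hydroxymethyl cyclopropane diester 7 (not isolated)
Conditions: HF·pyridine, THF, 0 °C → rt; then PPTS (cat.), PhMe, 60 °C
Reagents that add atoms: none
Why: desilylation frees the primary alcohol, which should lactonise (5-exo-trig acyl transfer) onto the one ester that is cis to it, installing the temporary γ-lactone ring with the aryl group endo and touching no stereocentre.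

**Step 5**
Reactants: 9 3-hydroxy-4,5-dimethoxybenzaldehyde
Product: 10 3-(benzyloxy)-4,5-dimethoxybenzaldehyde
Conditions: BnBr, K2CO3, DMF, rt
Reagents that add atoms: benzyl bromide, BrCc1ccccc1
Why: Williamson etherification masks the only acidic group against the later Lewis acid, hydride and sulfonylation steps, and benzyl can be removed last by hydrogenolysis.

**Step 6**
Reactants: 8 methyl (1R,5S,6S)-2-oxo-6-(3,4,5-trimethoxyphenyl)-3-oxabicyclo[3.1.0]hexane-1-carboxylate; 10 3-(benzyloxy)-4,5-dimethoxybenzaldehyde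
Product: 11 methyl (1S,5S,6R,8R)-8-[3-(benzyloxy)-4,5-dimethoxyphenyl]-2-oxo-6-(3,4,5-trimethoxyphenyl)-3,7-dioxabicyclo[3.3.0]octane-1-carboxylate (cis-fused, both aryl groups exo)
Conditions: 10 (2 equiv), Sn(OTf)2 (10 mol%), 4 Å MS, CH2Cl2, −20 °C → rt
Reagents that add atoms: none
Why: Sn(II) chelates the lactone and ester carbonyls on C1 of 8 and polarises the C1–C6 bond, the aldehyde oxygen of 10 attacks the benzylic carbon C6 anti to that bond (SN2-like, inversion), and the resulting oxocarbenium ion is captured, after rotation about C5–C6, by the tin enolate carbon C1. The closest known reaction type is the Lewis-acid-catalysed (3+2) annulation of 2-arylcyclopropane-1,1-dicarboxylates with aldehydes, a formal insertion of C=O into the activated cyclopropane bond that enlarges the three-membered ring by two atoms to a 2,5-cis-tetrahydrofuran. The only ring closed is the tetrahydrofuran, by a 5-(enolexo)-endo-trig aldol-type attack of the enolate carbon on the oxocarbenium carbon (C2–C3 bond of the target), the O1–C5 bond having formed in the intermolecular opening. C5 is set by inversion at the endo-aryl cyclopropane carbon (aryl cis to CH2 in 8 becomes trans in 11), C4 is carried over unchanged, the quaternary C3 is fixed by the lactone tether because the new bond can only form on the face that carries C6 (cis fusion), and C2 is set by an envelope transition state that places both aryl groups pseudo-equatorial on the convex face (2,5-cis). The step needs SN2 opening to outrun ionisation to a benzylic cation and C–C closure to outrun elimination, which the moderate donor strength of the 3,4,5-trimethoxyphenyl group, the strain of the all-cis bicyclic cyclopropane, the mild Lewis acid and the low temperature are meant to secure. Even if partial ionisation or reversible ring opening occurs, C4 is never broken, so enantiopurity should be kept and the exo,exo isomer 11 is also the expected thermodynamic product.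

**Step 7**
Reactants: 11 methyl (1S,5S,6R,8R)-8-[3-(benzyloxy)-4,5-dimethoxyphenyl]-2-oxo-6-(3,4,5-trimethoxyphenyl)-3,7-dioxabicyclo[3.3.0]octane-1-carboxylate
Product: 12 (1S,5S,6R,8S)-8-[3-(benzyloxy)-4,5-dimethoxyphenyl]-6-(3,4,5-trimethoxyphenyl)-3,7-dioxabicyclo[3.3.0]octan-2-one
Conditions: LiCl, H2O (2 equiv), DMSO, 140 °C
Reagents that add atoms: none
Why: in this Krapcho demethoxycarbonylation chloride should attack the methyl ester (SN2 at CH3, faster than at the lactone CH2), the carboxylate loses CO2, and protonation of the lactone enolate can only give the strain-free cis-fused lactone, which places the C3 hydrogen trans to the lactone and the C3 carbonyl trans to the C2 aryl group.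

**Step 8**
Reactants: 12 (1S,5S,6R,8S)-8-[3-(benzyloxy)-4,5-dimethoxyphenyl]-6-(3,4,5-trimethoxyphenyl)-3,7-dioxabicyclo[3.3.0]octan-2-one
Product: 13 [(2S,3R,4S,5R)-2-[3-(benzyloxy)-4,5-dimethoxyphenyl]-5-(3,4,5-trimethoxyphenyl)tetrahydrofuran-3,4-diyl]dimethanol
Conditions: LiAlH4, THF, 0 °C → rt; Rochelle salt work-up
Reagents that add atoms: none
Why: hydride reduction of the lactone to the 1,4-diol removes the tether without touching any stereocentre, the aryl ethers or the benzyl ether.

**Step 9**
Reactants: 13 [(2S,3R,4S,5R)-2-[3-(benzyloxy)-4,5-dimethoxyphenyl]-5-(3,4,5-trimethoxyphenyl)tetrahydrofuran-3,4-diyl]dimethanol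
Product: 14 [(2S,3R,4S,5R)-2-[3-(benzyloxy)-4,5-dimethoxyphenyl]-5-(3,4,5-trimethoxyphenyl)tetrahydrofuran-3,4-diyl]bis(methylene) dimethanesulfonate
Conditions: MsCl (3 equiv), Et3N, CH2Cl2, −10 °C
Reagents that add atoms: methanesulfonyl chloride, CS(=O)(=O)Cl
Why: sulfonylation of both primary alcohols with excess MsCl at low temperature should be faster than cyclisation of a mono-mesylate to the bicyclic ether.

**Step 10**
Reactants: 14 [(2S,3R,4S,5R)-2-[3-(benzyloxy)-4,5-dimethoxyphenyl]-5-(3,4,5-trimethoxyphenyl)tetrahydrofuran-3,4-diyl]bis(methylene) dimethanesulfonate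
Product: 15 (2S,3S,4R,5R)-2-[3-(benzyloxy)-4,5-dimethoxyphenyl]-3,4-dimethyl-5-(3,4,5-trimethoxyphenyl)tetrahydrofuran
Conditions: LiEt3BH, THF, 0 °C → 50 °C
Reagents that add atoms: none
Why: the triethylborohydride displaces primary mesylates by SN2 hydride transfer at carbon (with little S–O cleavage), so both CH2OMs groups should become CH3 while the ring stereocentres are not involved.

**Step 11**
Reactants: 15 (2S,3S,4R,5R)-2-[3-(benzyloxy)-4,5-dimethoxyphenyl]-3,4-dimethyl-5-(3,4,5-trimethoxyphenyl)tetrahydrofuran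
Product: 16 5-[(2S,3S,4R,5R)-3,4-dimethyl-5-(3,4,5-trimethoxyphenyl)tetrahydrofuran-2-yl]-2,3-dimethoxyphenol (CNP0293669.1)
Conditions: H2 (1 atm), 10% Pd/C, EtOAc, rt
Reagents that add atoms: none
Why: hydrogenolysis of the aryl benzyl ether on Pd/C in neutral EtOAc should be much faster than cleavage of the ring benzylic C–O bonds, so the phenol is released without change at the four stereocentres.

**Compound list**

1 | 5-iodo-1,2,3-trimethoxybenzene | COc1cc(I)cc(OC)c1OC | starting material
2 | tert-butyldimethyl(prop-2-yn-1-yloxy)silane | C#CCO[Si](C)(C)C(C)(C)C | starting material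
3 | tert-butyldimethyl{[3-(3,4,5-trimethoxyphenyl)prop-2-yn-1-yl]oxy}silane | COc1cc(C#CCO[Si](C)(C)C(C)(C)C)cc(OC)c1OC | intermediate
4 | (Z)-tert-butyldimethyl{[3-(3,4,5-trimethoxyphenyl)prop-2-en-1-yl]oxy}silane | COc1cc(/C=C\CO[Si](C)(C)C(C)(C)C)cc(OC)c1OC | intermediate
5 | dimethyl 2-(phenyl-λ3-iodanylidene)malonate | COC(=O)[C-]([I+]c1ccccc1)C(=O)OC | starting material
6 | dimethyl (2S,3S)-3-{[(tert-butyldimethylsilyl)oxy]methyl}-2-(3,4,5-trimethoxyphenyl)cyclopropane-1,1-dicarboxylate | COc1cc(cc(OC)c1OC)[C@@H]2[C@H](CO[Si](C)(C)C(C)(C)C)C2(C(=O)OC)C(=O)OC | intermediate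
7 | dimethyl (2S,3S)-3-(hydroxymethyl)-2-(3,4,5-trimethoxyphenyl)cyclopropane-1,1-dicarboxylate | COc1cc(cc(OC)c1OC)[C@@H]2[C@H](CO)C2(C(=O)OC)C(=O)OC | intermediate
8 | methyl (1R,5S,6S)-2-oxo-6-(3,4,5-trimethoxyphenyl)-3-oxabicyclo[3.1.0]hexane-1-carboxylate | COc1cc(cc(OC)c1OC)[C@@H]2[C@@H]3COC(=O)[C@]23C(=O)OC | intermediate
9 | 3-hydroxy-4,5-dimethoxybenzaldehyde | COc1cc(C=O)cc(O)c1OC | starting material
10 | 3-(benzyloxy)-4,5-dimethoxybenzaldehyde | COc1cc(C=O)cc(OCc2ccccc2)c1OC | intermediate
11 | methyl (1S,5S,6R,8R)-8-[3-(benzyloxy)-4,5-dimethoxyphenyl]-2-oxo-6-(3,4,5-trimethoxyphenyl)-3,7-dioxabicyclo[3.3.0]octane-1-carboxylate | COc1cc([C@H]2O[C@@H](c3cc(OC)c(OC)c(OC)c3)[C@H](COC4=O)[C@@]24C(=O)OC)cc(OCc5ccccc5)c1OC | intermediate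
12 | (1S,5S,6R,8S)-8-[3-(benzyloxy)-4,5-dimethoxyphenyl]-6-(3,4,5-trimethoxyphenyl)-3,7-dioxabicyclo[3.3.0]octan-2-one | COc1cc([C@H]2O[C@@H](c3cc(OC)c(OC)c(OC)c3)[C@H](COC4=O)[C@@H]24)cc(OCc5ccccc5)c1OC | intermediate
13 | [(2S,3R,4S,5R)-2-[3-(benzyloxy)-4,5-dimethoxyphenyl]-5-(3,4,5-trimethoxyphenyl)tetrahydrofuran-3,4-diyl]dimethanol | COc1cc([C@H]2O[C@@H](c3cc(OC)c(OC)c(OC)c3)[C@H](CO)[C@@H]2CO)cc(OCc4ccccc4)c1OC | intermediate
14 | [(2S,3R,4S,5R)-2-[3-(benzyloxy)-4,5-dimethoxyphenyl]-5-(3,4,5-trimethoxyphenyl)tetrahydrofuran-3,4-diyl]bis(methylene) dimethanesulfonate | COc1cc([C@H]2O[C@@H](c3cc(OC)c(OC)c(OC)c3)[C@H](COS(C)(=O)=O)[C@@H]2COS(C)(=O)=O)cc(OCc4ccccc4)c1OC | intermediate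
15 | (2S,3S,4R,5R)-2-[3-(benzyloxy)-4,5-dimethoxyphenyl]-3,4-dimethyl-5-(3,4,5-trimethoxyphenyl)tetrahydrofuran | COc1cc([C@H]2O[C@@H](c3cc(OC)c(OC)c(OC)c3)[C@H](C)[C@@H]2C)cc(OCc4ccccc4)c1OC | intermediate
16 | 5-[(2S,3S,4R,5R)-3,4-dimethyl-5-(3,4,5-trimethoxyphenyl)tetrahydrofuran-2-yl]-2,3-dimethoxyphenol | COc1cc([C@H]2O[C@@H](c3cc(OC)c(OC)c(OC)c3)[C@H](C)[C@@H]2C)cc(O)c1OC | target

**Step count and risks**

Total: 11 steps. Longest linear sequence: 10 steps (1–4, then 6–11); step 5 is a one-step side branch.

Steps most likely to fail: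

Step 6. The benzylic cyclopropane carbon may ionise before the weakly nucleophilic aldehyde attacks, which would lose the inversion pathway and with it the 4,5-trans control; the Lewis acid may also open or isomerise the cyclopropane without capture. The fallback divides the two bond formations and sets out from 8 and 10, coming back at 11. Aldehyde 10 is reduced (NaBH4, MeOH) to [3-(benzyloxy)-4,5-dimethoxyphenyl]methanol F4. This much better nucleophile opens 8 at the benzylic carbon with inversion under mild Lewis-acid catalysis (Sc(OTf)3, CH2Cl2; homo-conjugate addition of an alcohol to a donor–acceptor cyclopropane), giving the dibenzylic ether methyl (4S)-4-[(R)-{[3-(benzyloxy)-4,5-dimethoxybenzyl]oxy}(3,4,5-trimethoxyphenyl)methyl]-2-oxotetrahydrofuran-3-carboxylate F5. Oxidative C–H cleavage with DDQ (CH2Cl2, 4 Å MS; cross-dehydrogenative coupling) at the less hindered benzylic CH2 should generate the same oxocarbenium ion, which the 1,3-dicarbonyl carbon traps to close the ring to 11.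

Step 3. Face discrimination of the Z-alkene may be incomplete, a stepwise carbene addition to the electron-rich styrene may erode the cis geometry, and ylide formation at the allylic oxygen may compete. The fallback makes the carbene transfer intramolecular; it sets out from 4 and comes back at 8. Desilylation (TBAF, THF) gives (Z)-3-(3,4,5-trimethoxyphenyl)prop-2-en-1-ol F1. Acylation with methyl malonyl chloride and pyridine gives methyl (Z)-3-(3,4,5-trimethoxyphenyl)prop-2-en-1-yl malonate F2. Regitz diazo transfer (p-ABSA, Et3N, MeCN) gives methyl (Z)-3-(3,4,5-trimethoxyphenyl)prop-2-en-1-yl 2-diazomalonate F3. Intramolecular cyclopropanation with a chiral Cu(I)–bis(oxazoline) catalyst is concerted and geometrically constrained, so the Z-alkene should give the endo-aryl lactone 8 directly; if the enantiomeric purity is insufficient, the lactone is enriched by recrystallisation or preparative chromatography on a chiral phase.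

Step 7. At 140 °C the lactone enolate may expel the ring oxygen (retro-oxa-Michael), chloride may open the lactone at its O–CH2, or an aryl methyl ether may be cleaved. The fallback avoids both the hot nucleophile and a free enolate; it sets out from 11 and comes back at 12. Saponification (LiOH, THF/H2O/MeOH, 50 °C) followed by acidification, which relactonises the carboxyl group cis to the CH2OH, should give (1S,5S,6R,8R)-8-[3-(benzyloxy)-4,5-dimethoxyphenyl]-2-oxo-6-(3,4,5-trimethoxyphenyl)-3,7-dioxabicyclo[3.3.0]octane-1-carboxylic acid F6. Thermal decarboxylation of this β-carbonyl acid (PhMe, 100 °C) through the lactone enol then gives the cis-fused lactone 12.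

**Further compounds**

F1 | step 3 | (Z)-3-(3,4,5-trimethoxyphenyl)prop-2-en-1-ol | COc1cc(/C=C\CO)cc(OC)c1OC
F2 | step 3 | methyl (Z)-3-(3,4,5-trimethoxyphenyl)prop-2-en-1-yl malonate | COC(=O)CC(=O)OC/C=C\c1cc(OC)c(OC)c(OC)c1
F3 | step 3 | methyl (Z)-3-(3,4,5-trimethoxyphenyl)prop-2-en-1-yl 2-diazomalonate | COC(=O)C(=[N+]=[N-])C(=O)OC/C=C\c1cc(OC)c(OC)c(OC)c1
F4 | step 6 | [3-(benzyloxy)-4,5-dimethoxyphenyl]methanol | COc1cc(CO)cc(OCc2ccccc2)c1OC
F5 | step 6 | methyl (4S)-4-[(R)-{[3-(benzyloxy)-4,5-dimethoxybenzyl]oxy}(3,4,5-trimethoxyphenyl)methyl]-2-oxotetrahydrofuran-3-carboxylate | COc1cc(CO[C@@H](c2cc(OC)c(OC)c(OC)c2)[C@@H]3COC(=O)C3C(=O)OC)cc(OCc4ccccc4)c1OC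
F6 | step 7 | (1S,5S,6R,8R)-8-[3-(benzyloxy)-4,5-dimethoxyphenyl]-2-oxo-6-(3,4,5-trimethoxyphenyl)-3,7-dioxabicyclo[3.3.0]octane-1-carboxylic acid | COc1cc([C@H]2O[C@@H](c3cc(OC)c(OC)c(OC)c3)[C@H](COC4=O)[C@@]24C(=O)O)cc(OCc5ccccc5)c1OC
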